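**Retrosynthetic overview**

1. The cyclohexene is numbered C1 (CH bearing a coumarin), C2=C3(CH3), C4H2, C5(CH3)2, C6 (CH bearing the carbinol). The enabling feature is that C1 is the unsubstituted end of the allyl unit C1–C2=C3(CH3) of this ring. Its partner is C8 of the coumarin benzene ring, the C–H flanked by O1 and 7-OCH3 and para to 5-OCH3.
2. The key disconnection is C8–C1. It pairs free 5,7-dimethoxycoumarin (a C–H nucleophile) with a methyl-stabilised cyclohexenyl cation made from a C1 allylic alcohol. The C6 side chain sends the arene to the opposite face (1,6-trans), and both C1 alcohol epimers converge.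
3. The allylic alcohol is a reduced 6-substituted isophorone: C1 is the old C=O, and C3-CH3 and C5(CH3)2 are already in place. The C6–CH(OH) bond is cut by a catalytic enantioselective syn-Mukaiyama aldol with the 8-formylcoumarin. This aldol sets the carbinol and C6, and C1 is relayed from C6.
4. Both aryl units come from the same arene through its C8, once by formylation and once in the key step.
5. Ring order: no ring is built. Both coumarin bicycles (from 5,7-dimethoxycoumarin) and the cyclohexene (from isophorone) are bought intact.

Key step: step 6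

Assumption: read with the numbering above, the target is (1S,6R) with an (R)-carbinol, the two ring substituents are trans, and the C6/carbinol pair has the syn-aldol relationship. The (2R,3R)-tartrate-derived acyloxyborane is taken to expose the Re face of the aldehyde; if it does not, its mirror image is used.

**Step 1**
Reactants: 1 5,7-dimethoxycoumarin (citropten)
Product: 3 5,7-dimethoxy-2-oxo-2H-chromene-8-carbaldehyde, via alpha-chloro ether 2 (not isolated)
Conditions: Cl2CHOMe, TiCl4, CH2Cl2, 0 °C to rt; then ice-cold 1 M HCl
Reagents that add atoms: dichloromethyl methyl ether COC(Cl)Cl; water O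
Why: Rieche formylation (a Friedel–Crafts reaction of the TiCl4-activated dichloromethyl ether) should enter at C8, which is ortho to O1 and 7-OCH3, para to 5-OCH3 and less crowded than C6 between two methoxy groups, and hydrolysis of 2 on work-up releases the aldehyde.

**Step 2**
Reactants: 4 isophorone
Product: 6 1,5,5-trimethyl-3-(trimethylsilyloxy)cyclohexa-1,3-diene, via lithium dienolate 5 (not isolated)
Conditions: LDA (commercial solution), THF, −78 °C; then TMSCl, −78 °C to rt
Reagents that add atoms: chlorotrimethylsilane C[Si](C)(C)Cl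
Why: Kinetic silyl enol ether formation, in which LDA removes an alpha-prime proton at C6 and O-silylation of the cross-conjugated dienolate fixes this regiochemistry, so C6 is the only nucleophilic carbon.

**Step 3**
Reactants: 3 5,7-dimethoxy-2-oxo-2H-chromene-8-carbaldehyde; 6 1,5,5-trimethyl-3-(trimethylsilyloxy)cyclohexa-1,3-diene
Product: 8 (6R)-6-[(R)-hydroxy(5,7-dimethoxy-2-oxo-2H-chromen-8-yl)methyl]-3,5,5-trimethylcyclohex-2-en-1-one (syn aldol), via trimethylsilyl ether 7 (not isolated)
Conditions: (2R,3R)-2-O-(2,6-diisopropoxybenzoyl)tartaric acid (20 mol %) + BH3·THF (20 mol %), EtCN, 0 °C; then 3 and 6, −78 °C; then 1 M HCl, THF, 0 °C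
Reagents that add atoms: none
Why: Catalytic enantioselective Mukaiyama aldol through an open transition state, in which the acyloxyborane binds the aldehyde and exposes its Re face (giving the (R)-carbinol) and the antiperiplanar approach that keeps the aryl group away from the C5 gem-dimethyl group gives the syn pair, that is (6R); catalysts of this kind are syn-selective for cyclic enol silanes too, where closed transition states would give anti.

**Step 4**
Reactants: 8 syn aldol
Product: 9 (6R)-6-[(R)-(tert-butyldimethylsilyloxy)(5,7-dimethoxy-2-oxo-2H-chromen-8-yl)methyl]-3,5,5-trimethylcyclohex-2-en-1-one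
Conditions: TBSOTf, 2,6-lutidine, CH2Cl2, −78 to 0 °C
Reagents that add atoms: tert-butyldimethylsilyl triflate CC(C)(C)[Si](C)(C)OS(=O)(=O)C(F)(F)F
Why: Silyl triflate protection of a hindered secondary alcohol, in which the weak hindered base should avoid retro-aldol cleavage, any enol silane formed at the enone is hydrolysed on work-up, and no stereocentre is touched.

**Step 5**
Reactants: 9 silyl ether enone
Product: 10 (1R,6S)-6-[(R)-(tert-butyldimethylsilyloxy)(5,7-dimethoxy-2-oxo-2H-chromen-8-yl)methyl]-3,5,5-trimethylcyclohex-2-en-1-ol (expected major epimer, OH cis to the C6 side chain; the C1 epimer is carried along)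
Conditions: NaBH4, CeCl3·7H2O, MeOH/THF, −40 to 0 °C
Reagents that add atoms: none
Why: Luche reduction gives 1,2-reduction of the enone and leaves the coumarin lactone alone in a nearly neutral medium that disfavours O-to-O silyl migration, with hydride expected from the face opposite the C6 side chain; the configuration at C1 is of no consequence because step 6 erases it.

**Step 6**
Reactants: 10 allylic alcohol; 1 5,7-dimethoxycoumarin
Product: 12 8-[(1S,6R)-6-[(R)-(tert-butyldimethylsilyloxy)(5,7-dimethoxy-2-oxo-2H-chromen-8-yl)methyl]-3,5,5-trimethylcyclohex-2-en-1-yl]-5,7-dimethoxy-2H-chromen-2-one, via cyclohexenyl cation 11 (not isolated)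
Conditions: 1 (2.5 equiv), Ca(NTf2)2 (10 mol %), Bu4NPF6 (10 mol %), CH2Cl2, 0 °C to rt
Reagents that add atoms: none
Why: Ca(NTf2)2/Bu4NPF6 ionises the only free hydroxyl group of 10, both C1 epimers giving the same cyclohexenyl cation 11 (charge shared by C1 and the methyl-bearing C3), C8–H of 1 adds to C1, and loss of the proton restores the arene. The reaction type is a dehydrative Friedel–Crafts allylation of an alkoxyarene with a cyclic allylic alcohol, and its closest relative is the acid-catalysed cannabidiol coupling of p-mentha-2,8-dien-1-ol with olivetol, in which a doubly ortho-oxygenated arene carbon likewise adds to the secondary end of a 3-methylcyclohexenyl cation, trans to the neighbouring ring substituent. No ring is closed. The one new stereocentre, C1 (S), is controlled by C6, whose CH(OTBS)aryl group should stand pseudoaxial to escape the C5 gem-dimethyl group and so cover one face of the cation, leaving the arene to add to the other face and give the 1,6-trans product. Within the cation, C1 is preferred over C3 because attack at C3 would build a quaternary carbon from a di-ortho-substituted arene, is reversible and would leave the less substituted alkene, and within 1, C8 is preferred over C6 because its ring oxygen neighbour is tied back whereas C6 lies between two methoxy groups, the same preference used in step 1. The step also needs the electron-rich benzylic C–O bond to stay intact, which the bulky, weakly basic silyl ether secures while also preventing this oxygen from closing on C3 to a bridged ether before or after the coupling.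

**Step 7**
Reactants: 12 coupled silyl ether
Product: 13 8-[(1S,6R)-6-[(R)-hydroxy(5,7-dimethoxy-2-oxo-2H-chromen-8-yl)methyl]-3,5,5-trimethylcyclohex-2-en-1-yl]-5,7-dimethoxy-2H-chromen-2-one (IN0553)
Conditions: TBAF, AcOH, THF, rt to 40 °C
Reagents that add atoms: none
Why: Fluoride-induced desilylation driven by Si–F bond formation, in which the acetic acid buffer keeps both lactones closed, no strong acid is present that could ionise the benzylic alcohol or add it to the C2=C3 alkene, and no stereocentre is touched.

**Compound list**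

1 | 5,7-dimethoxy-2H-chromen-2-one (5,7-dimethoxycoumarin, citropten) | COc1cc(OC)c2ccc(=O)oc2c1 | starting material
2 | 8-[chloro(methoxy)methyl]-5,7-dimethoxy-2H-chromen-2-one (racemic alpha-chloro ether) | COc1cc(OC)c2ccc(=O)oc2c1C(Cl)OC | intermediate
3 | 5,7-dimethoxy-2-oxo-2H-chromene-8-carbaldehyde | COc1cc(OC)c2ccc(=O)oc2c1C=O | intermediate
4 | 3,5,5-trimethylcyclohex-2-en-1-one (isophorone) | CC1=CC(=O)CC(C)(C)C1 | starting material
5 | lithium cross-conjugated dienolate of isophorone (O–C1=C6, C2=C3) | [Li+].CC1=CC([O-])=CC(C)(C)C1 | intermediate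
6 | 1,5,5-trimethyl-3-(trimethylsilyloxy)cyclohexa-1,3-diene | CC1=CC(O[Si](C)(C)C)=CC(C)(C)C1 | intermediate
7 | trimethylsilyl ether of 8 | O=C1C=C(C)CC(C)(C)[C@@H]1[C@@H](O[Si](C)(C)C)c1c(OC)cc(OC)c2ccc(=O)oc12 | intermediate
8 | (6R)-6-[(R)-hydroxy(5,7-dimethoxy-2-oxo-2H-chromen-8-yl)methyl]-3,5,5-trimethylcyclohex-2-en-1-one | O=C1C=C(C)CC(C)(C)[C@@H]1[C@@H](O)c1c(OC)cc(OC)c2ccc(=O)oc12 | intermediate
9 | (6R)-6-[(R)-(tert-butyldimethylsilyloxy)(5,7-dimethoxy-2-oxo-2H-chromen-8-yl)methyl]-3,5,5-trimethylcyclohex-2-en-1-one | O=C1C=C(C)CC(C)(C)[C@@H]1[C@@H](O[Si](C)(C)C(C)(C)C)c1c(OC)cc(OC)c2ccc(=O)oc12 | intermediate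
10 | (1R,6S)-6-[(R)-(tert-butyldimethylsilyloxy)(5,7-dimethoxy-2-oxo-2H-chromen-8-yl)methyl]-3,5,5-trimethylcyclohex-2-en-1-ol | O[C@@H]1C=C(C)CC(C)(C)[C@@H]1[C@@H](O[Si](C)(C)C(C)(C)C)c1c(OC)cc(OC)c2ccc(=O)oc12 | intermediate
11 | 3-methylcyclohexenyl cation derived from 10 (charge on C1/C3, C6 and carbinol centres unchanged) | [CH+]1C=C(C)CC(C)(C)[C@@H]1[C@@H](O[Si](C)(C)C(C)(C)C)c1c(OC)cc(OC)c2ccc(=O)oc12 | intermediate
12 | tert-butyldimethylsilyl ether of 13, (1S,6R), (R) at the silyloxy carbon | COc1cc(OC)c2ccc(=O)oc2c1[C@H]1C=C(C)CC(C)(C)[C@@H]1[C@@H](O[Si](C)(C)C(C)(C)C)c1c(OC)cc(OC)c2ccc(=O)oc12 | intermediate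
13 | 8-[(1S,6R)-6-[(R)-hydroxy(5,7-dimethoxy-2-oxo-2H-chromen-8-yl)methyl]-3,5,5-trimethylcyclohex-2-en-1-yl]-5,7-dimethoxy-2H-chromen-2-one (IN0553) | COc1cc(OC)c2ccc(=O)oc2c1[C@H]1C=C(C)CC(C)(C)[C@@H]1[C@@H](O)c1c(OC)cc(OC)c2ccc(=O)oc12 | target

**Step count**

Total step count: 7.
Longest linear sequence: 6 steps (1 → 3 → 8 → 9 → 10 → 12 → 13; the line from 4 through 6 is equally long).

**Steps most likely to fail**

**Step 6.**
- Risk: the cation may lose a proton to give cyclohexadienes faster than the hindered, weakly nucleophilic arene captures it. Ionisation of the benzylic C–O bond, or attack through C6 of the arene, may also erode the result.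
- Fallback: this sets out from 10 and 1 and comes back at 12. It replaces the free cation by a stereospecific allyl–aryl cross-coupling on zerovalent palladium.
- The separated major (1R) epimer of 10 is treated with ClCO2Me and pyridine to give the allylic methyl carbonate F1.
- Compound 1 is iodinated at C8 (NIS, TFA, MeCN) to 8-iodo-5,7-dimethoxycoumarin F2. Miyaura borylation (B2pin2, PdCl2(dppf), KOAc, dioxane) then gives the pinacol boronate F3.
- Pd(PPh3)4 in THF joins F1 and F3 without added base, because the methoxide released on decarboxylation activates boron.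
- Ionisation occurs with inversion and puts palladium on the face opposite the C6 side chain. Aryl transfer and reductive elimination with retention at the less substituted terminus C1 should then give 12 with the same 1,6-trans arrangement.

**Step 3.**
- Risk: turnover may be slow with a deactivated, doubly ortho-substituted and Lewis-basic aldehyde and a neopentyl-type nucleophilic carbon. Facial or syn/anti selectivity may be poor.
- Fallback: this sets out from 4 and 3 and comes back at 10. It trades catalysis for a diastereoselective racemic aldol plus classical resolution.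
- The lithium dienolate of 4 (LDA, THF, −78 °C) is transmetalated with Cp2ZrCl2. Such zirconium enolates are syn-selective whatever the enolate geometry. Addition to 3 gives 8 together with its mirror image ent-8 F4.
- Silylation and Luche reduction as in steps 4 and 5 carry the pair through ent-9 F5 to 10 and ent-10 F6, and the major C1 epimer is purified.
- Esterification with (S)-methoxy(phenyl)acetic acid (DCC, DMAP, CH2Cl2) gives the ester of 10 F7 and the ester of ent-10 F8, which are separated by chromatography or crystallisation.
- K2CO3 in MeOH on F7, followed by mild acidification, returns 10.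

**Step 4.**
- Risk: silylation at the very hindered carbinol may be slow, with competing enol silylation and retro-aldol cleavage.
- Fallback: this sets out from 8 and comes back at 13. It merges protection and reduction in one Evans–Tishchenko reaction.
- CH3CHO and catalytic SmI2 in THF at −10 °C are used. The divalent samarium is first oxidised by the aldehyde to the active trivalent samarium alkoxide.
- Hydride is delivered from the hemiacetal on the carbinol oxygen to C1. This should give the hydroxy acetate F9, with the benzylic oxygen acylated and the allylic hydroxyl free and trans to the side chain.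
- Under the conditions of step 6, with 4 Å molecular sieves, the acetate carbonyl can cover the cis face of the cation while 1 adds trans. This gives the coupled acetate F10.
- K2CO3 in MeOH, followed by mild acidification, gives 13.

**Further compounds**

F1 | step 6 | (1R,6S)-6-[(R)-(tert-butyldimethylsilyloxy)(5,7-dimethoxy-2-oxo-2H-chromen-8-yl)methyl]-3,5,5-trimethylcyclohex-2-en-1-yl methyl carbonate | COC(=O)O[C@@H]1C=C(C)CC(C)(C)[C@@H]1[C@@H](O[Si](C)(C)C(C)(C)C)c1c(OC)cc(OC)c2ccc(=O)oc12
F2 | step 6 | 8-iodo-5,7-dimethoxy-2H-chromen-2-one | COc1cc(OC)c2ccc(=O)oc2c1I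
F3 | step 6 | 5,7-dimethoxy-8-(4,4,5,5-tetramethyl-1,3,2-dioxaborolan-2-yl)-2H-chromen-2-one | COc1cc(OC)c2ccc(=O)oc2c1B1OC(C)(C)C(C)(C)O1
F4 | step 3 | ent-8, (6S)-6-[(S)-hydroxy(5,7-dimethoxy-2-oxo-2H-chromen-8-yl)methyl]-3,5,5-trimethylcyclohex-2-en-1-one | O=C1C=C(C)CC(C)(C)[C@H]1[C@H](O)c1c(OC)cc(OC)c2ccc(=O)oc12
F5 | step 3 | ent-9, tert-butyldimethylsilyl ether of F4 | O=C1C=C(C)CC(C)(C)[C@H]1[C@H](O[Si](C)(C)C(C)(C)C)c1c(OC)cc(OC)c2ccc(=O)oc12
F6 | step 3 | ent-10, (1S,6R)-6-[(S)-(tert-butyldimethylsilyloxy)(5,7-dimethoxy-2-oxo-2H-chromen-8-yl)methyl]-3,5,5-trimethylcyclohex-2-en-1-ol | O[C@H]1C=C(C)CC(C)(C)[C@H]1[C@H](O[Si](C)(C)C(C)(C)C)c1c(OC)cc(OC)c2ccc(=O)oc12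
F7 | step 3 | (S)-methoxy(phenyl)acetate ester of 10 | O=C(O[C@@H]1C=C(C)CC(C)(C)[C@@H]1[C@@H](O[Si](C)(C)C(C)(C)C)c1c(OC)cc(OC)c2ccc(=O)oc12)[C@@H](OC)c1ccccc1
F8 | step 3 | (S)-methoxy(phenyl)acetate ester of ent-10 | O=C(O[C@H]1C=C(C)CC(C)(C)[C@H]1[C@H](O[Si](C)(C)C(C)(C)C)c1c(OC)cc(OC)c2ccc(=O)oc12)[C@@H](OC)c1ccccc1
F9 | step 4 | (1S,6S)-6-[(R)-acetoxy(5,7-dimethoxy-2-oxo-2H-chromen-8-yl)methyl]-3,5,5-trimethylcyclohex-2-en-1-ol | O[C@H]1C=C(C)CC(C)(C)[C@@H]1[C@@H](OC(C)=O)c1c(OC)cc(OC)c2ccc(=O)oc12
F10 | step 4 | O-acetyl derivative of 13, (1S,6R), (R) at the acetoxy carbon | COc1cc(OC)c2ccc(=O)oc2c1[C@H]1C=C(C)CC(C)(C)[C@@H]1[C@@H](OC(C)=O)c1c(OC)cc(OC)c2ccc(=O)oc12
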